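**Strategy.** The ten-membered carbocycle (ring A, germacrane numbering C1–C10) is disconnected at C1–C10, the bond joining the secondary carbinol C1 to the methyl-bearing tertiary carbinol C10. This cis-1,2-diol is the retron of a reductive carbonyl coupling. The key step is an SmI2-mediated intramolecular aldehyde–ketone pinacol cyclisation that, in one operation, closes ring A onto the trans-fused γ-lactone (ring B) and creates both hydroxyls and both stereocentres. Its precursor is an open-chain γ-lactone bearing a C1 aldehyde chain (C3 ketone masked as a dioxolane) on C6 and a C10 methyl ketone chain with the C8 isobutyrate on C7, released from a diene by double ozonolysis.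

Key step: step 13

Remark on numbering: germacrane numbering is used throughout. C1 = CH(OH), C3 = ketone, C4 = CH(CH3), C6 = lactone O–CH, C7 = ring-fusion CH, C8 = CH–O-isobutyrate, C10 = C(OH)CH3, C11/C12/C13 = lactone α-carbon, carbonyl and exocyclic methylene.

Remark on the chemistry: the C3 ketone and the C10 hydroxyl of the target can close reversibly to a five-membered hemiketal; the product is written as the open keto-diol.

**Route**

Step 1
Reactants: 1 (R)-4-benzyl-3-propanoyl-1,3-oxazolidin-2-one; 2 1-bromo-3-methylbut-2-ene (prenyl bromide)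
Product: 3 (4R)-4-benzyl-3-[(2S)-2,5-dimethylhex-4-enoyl]-1,3-oxazolidin-2-one
Conditions: NaN(SiMe3)2, THF, −78 °C; then 2, −78 to −40 °C
Reagents that add atoms: none
Why: Evans asymmetric alkylation, in which the chelated Z-sodium enolate of 1 is alkylated by the allylic bromide on the face opposite the benzyl group, sets C4 (S).

Step 2
Reactants: 3 (4R)-4-benzyl-3-[(2S)-2,5-dimethylhex-4-enoyl]-1,3-oxazolidin-2-one
Product: 4 (2S)-N-methoxy-N,2,5-trimethylhex-4-enamide
Conditions: MeONHMe·HCl, AlMe3, CH2Cl2, 0 °C to rt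
Reagents that add atoms: N,O-dimethylhydroxylamine hydrochloride, CNOC.Cl
Why: Aluminium-amide transamination (Weinreb amide formation) should displace the oxazolidinone at the exocyclic carbonyl without touching the α-stereocentre.

Step 3
Reactants: 4 (2S)-N-methoxy-N,2,5-trimethylhex-4-enamide; 5 allylmagnesium bromide (CH2=CHCH2MgBr)
Product: 6 (5S)-5,8-dimethylnona-1,7-dien-4-one
Conditions: CH2=CHCH2MgBr, THF, −78 °C; aq. NH4Cl quench at −78 °C
Reagents that add atoms: none
Why: Grignard addition to a Weinreb amide stops at the chelated tetrahedral adduct, so a cold quench should release the β,γ-unsaturated ketone without over-addition or conjugation of the allyl double bond.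

Step 4
Reactants: 6 (5S)-5,8-dimethylnona-1,7-dien-4-one
Product: 7 2-[(2S)-5-methylhex-4-en-2-yl]-2-(prop-2-en-1-yl)-1,3-dioxolane
Conditions: (Me3SiOCH2)2, Me3SiOTf (cat.), CH2Cl2, −78 to −20 °C; pyridine quench
Reagents that add atoms: 1,2-bis(trimethylsilyloxy)ethane, C[Si](C)(C)OCCO[Si](C)(C)C
Why: Noyori ketalisation under aprotic, low-temperature conditions should protect the C3 ketone as the dioxolane without enolisation, so neither the C4 centre nor the β,γ-double bond should move.

Step 5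
Reactants: 7 2-[(2S)-5-methylhex-4-en-2-yl]-2-(prop-2-en-1-yl)-1,3-dioxolane
Product: 8 (3S)-3-[2-(prop-2-en-1-yl)-1,3-dioxolan-2-yl]butanal
Conditions: O3 (1.0 equiv), pyridine, CH2Cl2, −78 °C; then PPh3
Reagents that add atoms: ozone, [O-][O+]=O
Why: Chemoselective ozonolysis, in which the electron-rich trisubstituted alkene reacts much faster than the monosubstituted allyl group, should cleave it alone to the C6 aldehyde.

Step 6
Reactants: 9 (S)-4-benzyl-1,3-oxazolidin-2-one; 10 methyl 4-chloro-4-oxobutanoate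
Product: 11 methyl 4-[(4S)-4-benzyl-2-oxo-1,3-oxazolidin-3-yl]-4-oxobutanoate
Conditions: n-BuLi, THF, −78 °C; then 10, −78 to 0 °C
Reagents that add atoms: none
Why: N-Acylation of the lithiated oxazolidinone with the acid chloride gives the succinate imide, the methyl ester being untouched at low temperature.

Step 7
Reactants: 11 methyl 4-[(4S)-4-benzyl-2-oxo-1,3-oxazolidin-3-yl]-4-oxobutanoate; 8 (3S)-3-[2-(prop-2-en-1-yl)-1,3-dioxolan-2-yl]butanal
Product: 13 (4S)-4-benzyl-3-{[(2R,3S)-5-oxo-2-{(2S)-2-[2-(prop-2-en-1-yl)-1,3-dioxolan-2-yl]propyl}oxolan-3-yl]carbonyl}-1,3-oxazolidin-2-one, via syn-aldol adduct 12 (not isolated)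
Conditions: Bu2BOTf, iPr2NEt, CH2Cl2, 0 °C; 8, −78 to 0 °C; H2O2, pH 7 buffer, MeOH; then PPTS (cat.), toluene, 50 °C
Reagents that add atoms: none
Why: Evans syn-aldol reaction, in which the Z-boron enolate of the imide (the ester is not enolised) adds through a chair Zimmerman–Traxler transition state under auxiliary control, sets C7 (S) and C6 (R), and the C6 hydroxyl then lactonises onto the methyl ester to give the trans-disubstituted γ-lactone (ring B).

Step 8
Reactants: 13 (4S)-4-benzyl-3-{[(2R,3S)-5-oxo-2-{(2S)-2-[2-(prop-2-en-1-yl)-1,3-dioxolan-2-yl]propyl}oxolan-3-yl]carbonyl}-1,3-oxazolidin-2-one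
Product: 14 S-ethyl (2R,3S)-5-oxo-2-{(2S)-2-[2-(prop-2-en-1-yl)-1,3-dioxolan-2-yl]propyl}oxolane-3-carbothioate
Conditions: EtSH, n-BuLi (LiSEt), THF, 0 °C
Reagents that add atoms: ethanethiol, CCS
Why: Thiolate cleavage of the N-acyloxazolidinone (transthioesterification) is selective for the activated exocyclic imide carbonyl, and the weakly basic thiolate should not epimerise C7.

Step 9
Reactants: 14 S-ethyl (2R,3S)-5-oxo-2-{(2S)-2-[2-(prop-2-en-1-yl)-1,3-dioxolan-2-yl]propyl}oxolane-3-carbothioate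
Product: 15 (2R,3S)-5-oxo-2-{(2S)-2-[2-(prop-2-en-1-yl)-1,3-dioxolan-2-yl]propyl}oxolane-3-carbaldehyde
Conditions: Et3SiH, Pd/CaCO3 poisoned with Pb(OAc)2 (Lindlar catalyst), acetone, rt
Reagents that add atoms: none
Why: Fukuyama reduction converts the thioester into the C8 aldehyde under neutral conditions, where the poisoned catalyst should spare the terminal alkene and the absence of base should avoid epimerisation or β-elimination at C7.

Step 10
Reactants: 15 (2R,3S)-5-oxo-2-{(2S)-2-[2-(prop-2-en-1-yl)-1,3-dioxolan-2-yl]propyl}oxolane-3-carbaldehyde; 16 (2-methylprop-2-en-1-yl)magnesium chloride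
Product: 18 (4R,5R)-4-[(1R)-1-hydroxy-3-methylbut-3-en-1-yl]-5-{(2S)-2-[2-(prop-2-en-1-yl)-1,3-dioxolan-2-yl]propyl}oxolan-2-one, via methallylborane 17 (not isolated)
Conditions: 16, (+)-Ipc2BOMe, Et2O, −78 °C to rt; then 15, −78 °C; H2O2, pH 7 buffer, MeOH
Reagents that add atoms: none
Why: Brown asymmetric allylboration, in which the methallylborane from the (+)-reagent adds through a chair transition state to the Re face of the aldehyde under reagent control, should set C8 (R) and deliver the isopropenyl group as a masked C10 methyl ketone.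

Step 11
Reactants: 18 (4R,5R)-4-[(1R)-1-hydroxy-3-methylbut-3-en-1-yl]-5-{(2S)-2-[2-(prop-2-en-1-yl)-1,3-dioxolan-2-yl]propyl}oxolan-2-one
Product: 19 (1R)-3-methyl-1-[(2R,3S)-5-oxo-2-{(2S)-2-[2-(prop-2-en-1-yl)-1,3-dioxolan-2-yl]propyl}oxolan-3-yl]but-3-en-1-yl 2-methylpropanoate
Conditions: iPrCOCl, pyridine, DMAP (cat.), CH2Cl2, 0 °C to rt
Reagents that add atoms: isobutyryl chloride, CC(C)C(Cl)=O
Why: Acylation of the secondary alcohol with the acid chloride under nucleophilic catalysis installs the C8 isobutyrate with retention.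

Step 12
Reactants: 19 (1R)-3-methyl-1-[(2R,3S)-5-oxo-2-{(2S)-2-[2-(prop-2-en-1-yl)-1,3-dioxolan-2-yl]propyl}oxolan-3-yl]but-3-en-1-yl 2-methylpropanoate
Product: 20 (1R)-3-oxo-1-[(2R,3S)-5-oxo-2-{(2S)-2-[2-(2-oxoethyl)-1,3-dioxolan-2-yl]propyl}oxolan-3-yl]butyl 2-methylpropanoate
Conditions: O3, CH2Cl2, −78 °C; then PPh3, −78 °C to rt
Reagents that add atoms: ozone, [O-][O+]=O
Why: Ozonolysis with reductive work-up cleaves both terminal alkenes at once, unveiling the C1 aldehyde and the C10 methyl ketone while ketal, lactone and ester are inert.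

Step 13
Reactants: 20 (1R)-3-oxo-1-[(2R,3S)-5-oxo-2-{(2S)-2-[2-(2-oxoethyl)-1,3-dioxolan-2-yl]propyl}oxolan-3-yl]butyl 2-methylpropanoate
Product: 21 (1S,4S,6R,7S,8R,10R)-3,3-ethylenedioxy-1,10-dihydroxy-8-isobutyryloxy-13-norgermacran-12,6-olide (cis-1,10-diol, lactone α-CH2)
Conditions: SmI2 (4 equiv), THF, 0 °C, slow addition of 20 (final 0.002 M); aq. NaHCO3
Reagents that add atoms: none
Why: Electron transfer from SmI2 to the aldehyde, the more easily reduced carbonyl, gives a C1 ketyl bound to trivalent samarium that adds to the C10 ketone carbonyl held on the same metal, and a second electron transfer with protonation on work-up gives the 1,2-diol. The closest known reaction type is the intramolecular pinacol coupling of keto-aldehydes with SmI2 or low-valent titanium, which is established for closing medium and large carbocycles. Ring A, the ten-membered carbocycle, is closed by joining the two carbonyl carbons head to head (ketyl addition to a carbonyl), and no smaller ring can form because no other acceptor is within reach. At C1 (S) and C10 (R) the cis relationship of the new hydroxyls should follow from the samarium-bridged diolate transition state, the C10 face should be set by attack anti to the C8–O bond of the β-acyloxy ketone in its dipole-minimised conformation (1,3-anti induction, C10 hydroxyl trans to the isobutyrate), and the trans-fused lactone at C6/C7 holds the chain in the folded conformer that delivers C1 accordingly. The step needs chemoselectivity for the two free carbonyls and cyclisation in preference to dimerisation: esters, lactone and ketal are inert to SmI2 without strongly donating additives, the reducible α-methylene group is not yet present, and slow addition at high dilution favours ring closure.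

Step 14
Reactants: 21 (1S,4S,6R,7S,8R,10R)-3,3-ethylenedioxy-1,10-dihydroxy-8-isobutyryloxy-13-norgermacran-12,6-olide
Product: 22 (1S,4S,6R,7S,8R,10R)-3,3-ethylenedioxy-1,10-O-isopropylidene-8-isobutyryloxy-13-norgermacran-12,6-olide (acetonide)
Conditions: 2-methoxypropene, PPTS (cat.), CH2Cl2, 0 °C to rt
Reagents that add atoms: 2-methoxypropene, COC(C)=C
Why: Acid-catalysed acetonide formation is specific for the cis-1,2-diol and masks both hydroxyls for the enolate chemistry that follows.

Step 15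
Reactants: 22 (1S,4S,6R,7S,8R,10R)-3,3-ethylenedioxy-1,10-O-isopropylidene-8-isobutyryloxy-13-norgermacran-12,6-olide
Product: 23 (1S,4S,6R,7S,8R,10R,11R)-13-(dimethylamino)-3,3-ethylenedioxy-1,10-O-isopropylidene-8-isobutyryloxygermacran-12,6-olide
Conditions: LiN(iPr)2, THF, −78 °C; (CH2=NMe2)I, −78 °C to rt
Reagents that add atoms: N,N-dimethylmethyleneiminium iodide (Eschenmoser's salt), C=[N+](C)C.[I-]
Why: Mannich reaction of the lactone lithium enolate, formed by kinetic deprotonation at the unhindered lactone α-CH2 and not at the isobutyrate methine, should give the amine by attack trans to the C7 substituent, the C11 configuration being of no consequence.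

Step 16
Reactants: 23 (1S,4S,6R,7S,8R,10R,11R)-13-(dimethylamino)-3,3-ethylenedioxy-1,10-O-isopropylidene-8-isobutyryloxygermacran-12,6-olide
Product: 25 (1S,4S,6R,7S,8R,10R)-3,3-ethylenedioxy-1,10-O-isopropylidene-8-isobutyryloxygermacr-11(13)-en-12,6-olide, via quaternary ammonium iodide 24 (not isolated)
Conditions: MeI, MeOH, rt; then NaHCO3, H2O/CH2Cl2, rt
Reagents that add atoms: none
Why: Quaternisation of the tertiary amine followed by mild base-induced β-elimination (Hofmann-type, E1cB) releases the exocyclic α-methylene lactone.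

Step 17
Reactants: 25 (1S,4S,6R,7S,8R,10R)-3,3-ethylenedioxy-1,10-O-isopropylidene-8-isobutyryloxygermacr-11(13)-en-12,6-olide
Product: 26 (1S,4S,6R,7S,8R,10R)-1,10-dihydroxy-8-isobutyryloxy-3-oxogermacr-11(13)-en-12,6-olide (target)
Conditions: HCl (1 M, aq.), THF, rt
Reagents that add atoms: water, O
Why: Aqueous acid hydrolysis removes the acetonide and the dioxolane in one operation, liberating the 1,10-diol and the C3 ketone under conditions that ester, lactone and the C4 centre should tolerate.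

**Compound list**

1 | (R)-4-benzyl-3-propanoyl-1,3-oxazolidin-2-one | CCC(=O)N1[C@H](Cc2ccccc2)COC1=O | starting material
2 | 1-bromo-3-methylbut-2-ene | CC(C)=CCBr | starting material
3 | (4R)-4-benzyl-3-[(2S)-2,5-dimethylhex-4-enoyl]-1,3-oxazolidin-2-one | CC(C)=CC[C@H](C)C(=O)N1[C@H](Cc2ccccc2)COC1=O | intermediate
4 | (2S)-N-methoxy-N,2,5-trimethylhex-4-enamide | CC(C)=CC[C@H](C)C(=O)N(C)OC | intermediate
5 | allylmagnesium bromide | C=CC[Mg]Br | starting material
6 | (5S)-5,8-dimethylnona-1,7-dien-4-one | C=CCC(=O)[C@@H](C)CC=C(C)C | intermediate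
7 | 2-[(2S)-5-methylhex-4-en-2-yl]-2-(prop-2-en-1-yl)-1,3-dioxolane | C=CCC1(OCCO1)[C@@H](C)CC=C(C)C | intermediate
8 | (3S)-3-[2-(prop-2-en-1-yl)-1,3-dioxolan-2-yl]butanal | C=CCC1(OCCO1)[C@@H](C)CC=O | intermediate
9 | (S)-4-benzyl-1,3-oxazolidin-2-one | O=C1N[C@@H](Cc2ccccc2)CO1 | starting material
10 | methyl 4-chloro-4-oxobutanoate | COC(=O)CCC(Cl)=O | starting material
11 | methyl 4-[(4S)-4-benzyl-2-oxo-1,3-oxazolidin-3-yl]-4-oxobutanoate | COC(=O)CCC(=O)N1[C@@H](Cc2ccccc2)COC1=O | intermediate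
12 | methyl (3S,4R,6S)-3-{[(4S)-4-benzyl-2-oxo-1,3-oxazolidin-3-yl]carbonyl}-4-hydroxy-6-[2-(prop-2-en-1-yl)-1,3-dioxolan-2-yl]heptanoate | COC(=O)C[C@H](C(=O)N1[C@@H](Cc2ccccc2)COC1=O)[C@H](O)C[C@H](C)C3(CC=C)OCCO3 | intermediate
13 | (4S)-4-benzyl-3-{[(2R,3S)-5-oxo-2-{(2S)-2-[2-(prop-2-en-1-yl)-1,3-dioxolan-2-yl]propyl}oxolan-3-yl]carbonyl}-1,3-oxazolidin-2-one | O=C1C[C@H](C(=O)N2[C@@H](Cc3ccccc3)COC2=O)[C@@H](C[C@H](C)C4(CC=C)OCCO4)O1 | intermediate
14 | S-ethyl (2R,3S)-5-oxo-2-{(2S)-2-[2-(prop-2-en-1-yl)-1,3-dioxolan-2-yl]propyl}oxolane-3-carbothioate | O=C1C[C@H](C(=O)SCC)[C@@H](C[C@H](C)C2(CC=C)OCCO2)O1 | intermediate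
15 | (2R,3S)-5-oxo-2-{(2S)-2-[2-(prop-2-en-1-yl)-1,3-dioxolan-2-yl]propyl}oxolane-3-carbaldehyde | O=C1C[C@H](C=O)[C@@H](C[C@H](C)C2(CC=C)OCCO2)O1 | intermediate
16 | (2-methylprop-2-en-1-yl)magnesium chloride | CC(=C)C[Mg]Cl | starting material
17 | B-(2-methylprop-2-en-1-yl)diisopinocampheylborane from (+)-Ipc2BOMe | CC(=C)CB([C@@H]1[C@@H](C)[C@@H]2C[C@H](C1)C2(C)C)[C@@H]1[C@@H](C)[C@@H]2C[C@H](C1)C2(C)C | intermediate
18 | (4R,5R)-4-[(1R)-1-hydroxy-3-methylbut-3-en-1-yl]-5-{(2S)-2-[2-(prop-2-en-1-yl)-1,3-dioxolan-2-yl]propyl}oxolan-2-one | O=C1C[C@H]([C@H](O)CC(C)=C)[C@@H](C[C@H](C)C2(CC=C)OCCO2)O1 | intermediate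
19 | (1R)-3-methyl-1-[(2R,3S)-5-oxo-2-{(2S)-2-[2-(prop-2-en-1-yl)-1,3-dioxolan-2-yl]propyl}oxolan-3-yl]but-3-en-1-yl 2-methylpropanoate | O=C1C[C@H]([C@H](OC(=O)C(C)C)CC(C)=C)[C@@H](C[C@H](C)C2(CC=C)OCCO2)O1 | intermediate
20 | (1R)-3-oxo-1-[(2R,3S)-5-oxo-2-{(2S)-2-[2-(2-oxoethyl)-1,3-dioxolan-2-yl]propyl}oxolan-3-yl]butyl 2-methylpropanoate | O=C1C[C@H]([C@H](OC(=O)C(C)C)CC(C)=O)[C@@H](C[C@H](C)C2(CC=O)OCCO2)O1 | intermediate
21 | (1S,4S,6R,7S,8R,10R)-3,3-ethylenedioxy-1,10-dihydroxy-8-isobutyryloxy-13-norgermacran-12,6-olide | C1C(=O)O[C@@H]2C[C@H](C)C3(OCCO3)C[C@H](O)[C@](C)(O)C[C@@H](OC(=O)C(C)C)[C@@H]12 | intermediate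
22 | (1S,4S,6R,7S,8R,10R)-3,3-ethylenedioxy-1,10-O-isopropylidene-8-isobutyryloxy-13-norgermacran-12,6-olide | C1C(=O)O[C@@H]2C[C@H](C)C3(OCCO3)C[C@@H]4OC(C)(C)O[C@]4(C)C[C@@H](OC(=O)C(C)C)[C@@H]12 | intermediate
23 | (1S,4S,6R,7S,8R,10R,11R)-13-(dimethylamino)-3,3-ethylenedioxy-1,10-O-isopropylidene-8-isobutyryloxygermacran-12,6-olide | CN(C)C[C@@H]1C(=O)O[C@@H]2C[C@H](C)C3(OCCO3)C[C@@H]4OC(C)(C)O[C@]4(C)C[C@@H](OC(=O)C(C)C)[C@@H]12 | intermediate
24 | trimethylammonium iodide of 23 (N-methyl quaternary salt) | C[N+](C)(C)C[C@@H]1C(=O)O[C@@H]2C[C@H](C)C3(OCCO3)C[C@@H]4OC(C)(C)O[C@]4(C)C[C@@H](OC(=O)C(C)C)[C@@H]12.[I-] | intermediate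
25 | (1S,4S,6R,7S,8R,10R)-3,3-ethylenedioxy-1,10-O-isopropylidene-8-isobutyryloxygermacr-11(13)-en-12,6-olide | C=C1C(=O)O[C@@H]2C[C@H](C)C3(OCCO3)C[C@@H]4OC(C)(C)O[C@]4(C)C[C@@H](OC(=O)C(C)C)[C@@H]12 | intermediate
26 | (1S,4S,6R,7S,8R,10R)-1,10-dihydroxy-8-isobutyryloxy-3-oxogermacr-11(13)-en-12,6-olide | C=C1C(=O)O[C@@H]2C[C@H](C)C(=O)C[C@H](O)[C@](C)(O)C[C@@H](OC(=O)C(C)C)[C@@H]12 | target

**Step count**

Total: 17 steps. Longest linear sequence: 16 steps (steps 1–5 and 7–17, from compound 1).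

**Steps most likely to fail, with fallbacks**

Step 13. Ring closure may lose to intermolecular coupling or to simple carbonyl reduction, and the diol may form on the wrong face or with the trans relationship. The fallback sets out from diene 19. Ring-closing metathesis with the second-generation Grubbs catalyst (toluene, 80 °C, high dilution) forms the same C1–C10 bond as the trisubstituted double bond of (4S,6R,7S,8R)-3,3-ethylenedioxy-8-isobutyryloxy-13-norgermacr-1(10)Z-en-12,6-olide F1, with loss of ethene. The Z geometry expected for a ten-membered ring, followed by syn-dihydroxylation from the peripheral face (OsO4 cat., NMO, acetone/H2O), should give the cis-diol, and the route is rejoined at compound 21.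

Step 10. Facial selectivity of the allylboration may be eroded by the resident C7 centre, and the aldehyde may epimerise or undergo β-elimination before it reacts. The fallback sets out from aldehyde 15. A boron-mediated aldol reaction with acetone (acetone, (Ipc)2BCl of the enantiomeric series that directs attack to the Re face, Et3N, Et2O, −78 °C) gives (4R,5R)-4-[(1R)-1-hydroxy-3-oxobutyl]-5-{(2S)-2-[2-(prop-2-en-1-yl)-1,3-dioxolan-2-yl]propyl}oxolan-2-one F2 with the C10 ketone already in place. Acylation (iPrCOCl, pyridine, 0 °C) gives (1R)-3-oxo-1-[(2R,3S)-5-oxo-2-{(2S)-2-[2-(prop-2-en-1-yl)-1,3-dioxolan-2-yl]propyl}oxolan-3-yl]butyl 2-methylpropanoate F3. Ozonolysis of its single alkene (O3; PPh3) rejoins the route at compound 20.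

Step 9. The palladium hydride may reduce or isomerise the terminal alkene, and decarbonylation of the acylpalladium intermediate may compete. The fallback sets out from imide 13. NaBH4 (THF/H2O, 0 °C) reduces the imide carbonyl chemoselectively, with release of the auxiliary, to (4R,5R)-4-(hydroxymethyl)-5-{(2S)-2-[2-(prop-2-en-1-yl)-1,3-dioxolan-2-yl]propyl}oxolan-2-one F4. Oxidation with Dess–Martin periodinane (NaHCO3, CH2Cl2) then rejoins the route at compound 15.

Further compounds
F1 | step 13 | (4S,6R,7S,8R)-3,3-ethylenedioxy-8-isobutyryloxy-13-norgermacr-1(10)Z-en-12,6-olide | C1C(=O)O[C@@H]2C[C@H](C)C3(OCCO3)C/C=C(C)\C[C@@H](OC(=O)C(C)C)[C@@H]12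
F2 | step 10 | (4R,5R)-4-[(1R)-1-hydroxy-3-oxobutyl]-5-{(2S)-2-[2-(prop-2-en-1-yl)-1,3-dioxolan-2-yl]propyl}oxolan-2-one | O=C1C[C@H]([C@H](O)CC(C)=O)[C@@H](C[C@H](C)C2(CC=C)OCCO2)O1
F3 | step 10 | (1R)-3-oxo-1-[(2R,3S)-5-oxo-2-{(2S)-2-[2-(prop-2-en-1-yl)-1,3-dioxolan-2-yl]propyl}oxolan-3-yl]butyl 2-methylpropanoate | O=C1C[C@H]([C@H](OC(=O)C(C)C)CC(C)=O)[C@@H](C[C@H](C)C2(CC=C)OCCO2)O1
F4 | step 9 | (4R,5R)-4-(hydroxymethyl)-5-{(2S)-2-[2-(prop-2-en-1-yl)-1,3-dioxolan-2-yl]propyl}oxolan-2-one | O=C1C[C@H](CO)[C@@H](C[C@H](C)C2(CC=C)OCCO2)O1
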